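## The problem

The target is an unsymmetrical ether of two 4',7,8-trihydroxyflavan-3,4-diols joined through O4. Unit A is all-cis (2R,3R,4R) and unit B is 2,3-trans-3,4-cis (2S,3R,4R), so the halves differ at C2 and one monomer cannot serve for both without a late correction. The link is a di-secondary ether between two benzylic carbons, each ortho to O1 and para to O7 of its own ring A. Such a bond is hard to make by substitution and ionises under acid, and a flavan-4-yl cation is captured trans to O3, the opposite of the 3,4-cis relation both units need. C2 and C3 of each unit can be set by reagent control, and C4 of unit B can be relayed from C2 by addition to a flav-3-ene anti to the aryl group. C4 of unit A has to end cis to an axial O3 and has no such relay, so C2 and C3 must control it in the step that makes it. The free phenols limit the end game: 4'-OH para to C2 and 7-OH para to C4 open quinone methide pathways under base, the catechol rings oxidise, and the benzylic ethers do not survive acid. The enabling feature is that C4 of unit A is bonded both to the bridging oxygen and to C4a, the ring A carbon ortho to O1 and para to O7, the most nucleophilic position of a pyrogallol ether. C4 is therefore a masked acetal carbon: a C2–C3–C4 chain hung on O1, with C4 at the oxocarbenium level and unit B already on its oxygen, can close ring C of unit A by arylation.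

## Retrosynthesis

**Deprotection (31 from 30 from 29).** Six O–benzyl bonds and two O–mesyl bonds are cut. Benzyl ethers mask every oxygen that must stay covered to the end because they leave by neutral hydrogenolysis. The two mesylates on ring A of unit B are electronic control elements for the ring closure; they are removed first, from 29, with LDA at low temperature, so that the catechol of 30 never meets hot base. The hydrogenolysis must stop before the hindered interflavan ether is attacked.

**Key disconnection (29 from 27 through 28).** The C4–C4a bond of unit A is cut, which opens ring C to oxocarbenium ion 28 and so to the mixed acetal 27. Against a cut at either C4–O bond, this one makes the ether as part of an acetal and creates C4 of unit A in a ring closure steered by C2 and C3. The forward step has to ionise the right acetal substituent, arylate at C4a only, and place O4 cis to O3.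

**Acetal carbon from an ester (27 from 25).** The acetal C–OAc bond is traced to the carbonyl of ester 25 by reductive acetylation. A mixed methyl acetal made by acid-promoted exchange was set aside: any acid that exchanges an alkoxy group also generates the oxocarbenium ion before unit B is attached, and the arene would trap it as a 4-methoxyflavan. Acetate is also by far the better leaving group in 27, so the ionisation site is fixed by structure.

**Union of the halves (25 from 13 and 24).** The acyl–oxygen bond is cut, giving acid 13 (C2–C4 of unit A with its aryl ether) and flavan-4-ol 24 (unit B). An ester is the easiest bond to make between two hindered fragments, and C4 of unit B is not touched. The mesylates of 24 sit para and meta to C4a, so the O–C4 bond of unit B in 28 does not fragment to a benzylic cation. A cyclic carbonate would serve the same purpose but would not survive i-Bu2AlH.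

**Aryl ether of unit A (13 from 11, 10, then 6 and 9).** The O1–C8a bond is cut to secondary alcohol 6 and aryl iodide 9. Coupling at the aryl carbon retains the benzylic centre, which no displacement at a para-alkoxybenzylic carbon would guarantee. The coupling is done at the alcohol oxidation level, with the terminus as a silyl ether, because a β-aryloxy or β-hydroxy carbonyl compound would suffer β-elimination or retro-aldol cleavage under hot carbonate. The price is a protection, a deprotection and an oxidation (10 to 11 to 13, through aldehyde 12). Iodide 9 comes from 3-bromocatechol 7 through bromide 8.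

**Chain stereocentres of unit A (6 from 5 from 4, from 1 and 2).** The C2–C3 bond is cut by a syn glycolate aldol between imide 1 and aldehyde 2 through boron enolate 3. Against dihydroxylation of a cinnamate, the aldol delivers the two oxygens already differentiated (free benzylic hydroxyl, benzyl ether at C3), so no regioselective alkylation is needed. Reduction of 4 to diol 5 and primary silylation give 6.

**Oxygenation of unit B (24 from 22 from 21).** The C3–O and C4–O bonds are cut back to flav-3-ene 21. Syn dihydroxylation anti to the 2-aryl group gives exactly the 2,3-trans-3,4-cis pattern, so C2 controls both new centres. Stannylene acetal 23 then directs the benzyl group to the equatorial O3.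

**C2 of unit B (21 from 20 from 19, from 17 and 18).** The C2–aryl bond is cut to chromone 17 and boronic acid 18. A catalytic asymmetric conjugate addition sets the only reagent-controlled centre of unit B on a flat, achiral substrate. Reduction to 20 and dehydration move the double bond into place.

**Ring A of unit B (17 from 15 from 14).** The chromone C2 carbon is removed (enaminone 16), leaving ketone 15, the 3,4-bis-mesylate of gallacetophenone 14. Mesylation at the start means ring A never has to be reprotected.

## Roads not taken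

**Alternative 1:** The cut is O1–C2 of unit B, opened and re-formed. The forward key step treats the all-cis dimer A1 (one free ring B phenol) with DBU; the pyran ring opens to a para-quinone methide and the ring A phenoxide re-adds to C2 from the other face, giving A2.
- Merits: both halves come from one all-cis monomer series, which would save roughly the seven steps spent here on unit B, and the 2,3-trans product is the more stable epimer.
- Weak points: the step is an equilibration, so the epimers would have to be separated. The ring-opened phenoxide is ortho to C4a and can expel the C4 alkoxide, which would break the interflavan ether. The idea also does not say how the ether of A1 is made with both C4 centres cis to O3.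
- Comparison: in monomer economy this road is better. The chosen plan sets against it that it builds the ether during ring formation and fixes C2 of each unit by reagent control before the halves meet.

**Alternative 2:** Both O1–C8a bonds are cut. The forward key step is a double intramolecular Ullmann etherification (CuI, 3,4,7,8-tetramethyl-1,10-phenanthroline, Cs2CO3) of the open-chain dibromo diol A3, giving octabenzyl ether A4.
- Merits: no stereocentre is created in the key step, so the C4 selectivity question of the chosen plan does not arise. One hydrogenolysis finishes the synthesis, with no sulfonate detour.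
- Weak points: A3 must already hold the di-secondary dibenzylic ether between two fully substituted open chains, and no reliable way to form that bond with control at both carbons is offered. Each aryl bromide is flanked by a benzyloxy group and a branched benzylic carbon, and two such closures must both succeed at high temperature.
- Comparison: this road is safer on stereochemistry at C4. The chosen plan answers with an ether that arises from an ester, and with ring A used as a nucleophile at its most reactive carbon instead of as a hindered electrophile.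

**Alternative 3:** The cut is C5–C6 and C4a–C8a of ring A of unit B. The forward key step is a Stille coupling of chlorocyclobutenone A5 with alkenylstannane A6 (Pd2(dba)3, tri(2-furyl)phosphine); the alkenylcyclobutenone opens to a dienylketene, which closes and tautomerises to phenol A7.
- Merits: the oxygen pattern of ring A is unambiguous and the one free phenol is exactly the future O1, so O1 is told apart from O7 and O8 without any selectivity question.
- Weak points: a pyrogallol ring that can be bought is built from four-carbon and two-carbon pieces. A6 must already contain complete unit A, the interflavan ether and three chain stereocentres, so the sequence is long and linear. The thermal step heats an allylic, benzylic ether, and ring C of unit B would still have to be closed with inversion at a para-alkoxybenzylic carbon.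
- Comparison: this road wins only on the differentiation of the ring A oxygens. The chosen plan reaches the same differentiation by chelation-controlled mesylation of 14 and is much shorter.

Key step: step 18

Remarks on assumptions:
- Imide 1 is used as purchased; it is otherwise one N-acylation from (S)-4-benzyloxazolidin-2-one.
- The sense of induction in step 11 is assumed to follow that of the same catalyst with cyclic enones, which predicts the 2R product from the (S)-ligand; if it were opposite, the (R)-ligand would be used.
- Acetate 27 is expected as a mixture of the two acetal epimers and is used as such; its SMILES leaves that centre undefined.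

## Route

Step 1
Reactants: 1 (4S)-4-benzyl-3-[(benzyloxy)acetyl]-1,3-oxazolidin-2-one; 2 4-(benzyloxy)benzaldehyde
Product: 4 (4S)-4-benzyl-3-[(2S,3R)-2-(benzyloxy)-3-[4-(benzyloxy)phenyl]-3-hydroxypropanoyl]-1,3-oxazolidin-2-one, via boron enolate 3 (not isolated)
Conditions: n-Bu2BOTf, Et3N, CH2Cl2, −78 to 0 °C; 2, −78 to 0 °C; pH 7 buffer, MeOH, H2O2
Reagents that add atoms: none
Why: Evans syn aldol; the (Z)-boron enolate 3 reacts through a closed chair transition state in which the benzyl group of the auxiliary shields one face, which sets both chain centres (the future C3 and C2 of unit A) and places the benzyl ether on the correct oxygen from the start.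

Step 2
Reactants: 4 syn-aldol adduct
Product: 5 (1R,2R)-2-(benzyloxy)-1-[4-(benzyloxy)phenyl]propane-1,3-diol
Conditions: LiBH4, THF, MeOH (1 equiv), 0 °C
Reagents that add atoms: none
Why: Reductive cleavage of the imide to the primary alcohol with release of the auxiliary; neither stereocentre is touched.

Step 3
Reactants: 5 diol
Product: 6 (1R,2R)-2-(benzyloxy)-1-[4-(benzyloxy)phenyl]-3-[(triisopropylsilyl)oxy]propan-1-ol
Conditions: i-Pr3SiCl, imidazole, CH2Cl2, 0 °C to rt
Reagents that add atoms: chlorotri(propan-2-yl)silane, CC(C)[Si](Cl)(C(C)C)C(C)C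
Why: Silylation with a bulky chlorosilane is selective for the primary hydroxyl; the triisopropylsilyl group is chosen because it should not migrate to the neighbouring alkoxide under the basic coupling of step 6.

Step 4
Reactants: 7 3-bromobenzene-1,2-diol
Product: 8 1,2-bis(benzyloxy)-3-bromobenzene
Conditions: BnBr, K2CO3, DMF, 50 °C
Reagents that add atoms: benzyl bromide, BrCc1ccccc1
Why: Williamson etherification of both phenols.

Step 5
Reactants: 8 1,2-bis(benzyloxy)-3-bromobenzene
Product: 9 1,2-bis(benzyloxy)-3-iodobenzene
Conditions: NaI, CuI (5 mol %), trans-N,N'-dimethylcyclohexane-1,2-diamine (10 mol %), 1,4-dioxane, 110 °C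
Reagents that add atoms: sodium iodide, [Na+].[I-]
Why: Copper-catalysed aromatic Finkelstein exchange, driven by precipitation of NaBr; the iodide is the better partner for the C–O coupling that follows.

Step 6
Reactants: 6 secondary benzylic alcohol; 9 1,2-bis(benzyloxy)-3-iodobenzene
Product: 10 [(2R,3R)-2-(benzyloxy)-3-[4-(benzyloxy)phenyl]-3-[2,3-bis(benzyloxy)phenoxy]propoxy]triisopropylsilane
Conditions: CuI (10 mol %), 3,4,7,8-tetramethyl-1,10-phenanthroline (20 mol %), Cs2CO3, 4 Å sieves, toluene, 100 °C, 9 in excess
Reagents that add atoms: none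
Why: Ullmann-type copper-catalysed coupling of a secondary alcohol with an aryl iodide; the bond is formed at the aryl carbon, so the benzylic centre (future C2 of unit A) is retained, and the substrate holds no carbonyl group that could undergo retro-aldol cleavage or β-elimination.

Step 7
Reactants: 10 silyl ether
Product: 11 (2R,3R)-2-(benzyloxy)-3-[4-(benzyloxy)phenyl]-3-[2,3-bis(benzyloxy)phenoxy]propan-1-ol
Conditions: Bu4NF, THF, 0 °C to rt
Reagents that add atoms: none
Why: Fluoride cleavage of the silyl ether; all other groups are inert.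

Step 8
Reactants: 11 primary alcohol
Product: 13 (2S,3R)-2-(benzyloxy)-3-[4-(benzyloxy)phenyl]-3-[2,3-bis(benzyloxy)phenoxy]propanoic acid, via aldehyde 12 (not isolated)
Conditions: TEMPO (0.2 equiv), PhI(OAc)2 (2.2 equiv), MeCN/H2O 1:1, rt
Reagents that add atoms: water, O
Why: Oxoammonium oxidation in wet acetonitrile takes the alcohol through aldehyde 12 and its hydrate to the acid under near-neutral conditions, so the β-aryloxy aldehyde never meets base and should neither epimerise nor eliminate.

Step 9
Reactants: 14 1-(2,3,4-trihydroxyphenyl)ethan-1-one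
Product: 15 4-acetyl-3-hydroxy-1,2-phenylene dimethanesulfonate
Conditions: MsCl (2.05 equiv), Et3N (2.2 equiv), CH2Cl2, −40 to 0 °C
Reagents that add atoms: methanesulfonyl chloride, CS(=O)(=O)Cl
Why: Sulfonylation of the two free phenols; the 2-hydroxyl is hydrogen-bonded to the ketone and is the least reactive, as in the usual selective 3,4-protection of this ketone.

Step 10
Reactants: 15 bis-mesylate ketone
Product: 17 4-oxo-4H-chromene-7,8-diyl dimethanesulfonate, via enaminone 16 (not isolated)
Conditions: Me2NCH(OMe)2, toluene, 90 °C; evaporate; conc. HCl, CH2Cl2, 40 °C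
Reagents that add atoms: N,N-dimethylformamide dimethyl acetal, COC(OC)N(C)C
Why: Condensation of the methyl ketone to the enaminone and acid-induced cyclisation with loss of dimethylamine, the standard chromone synthesis from 2-hydroxyacetophenones.

Step 11
Reactants: 17 chromone; 18 [4-(benzyloxy)phenyl]boronic acid
Product: 19 (2R)-2-[4-(benzyloxy)phenyl]-4-oxo-3,4-dihydro-2H-chromene-7,8-diyl dimethanesulfonate
Conditions: Pd(OCOCF3)2 (5 mol %), (S)-t-BuPyOx (6 mol %), NH4PF6 (30 mol %), H2O (5 equiv), ClCH2CH2Cl, 60 °C
Reagents that add atoms: none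
Why: Palladium-catalysed asymmetric conjugate addition of an arylboronic acid to a chromone, a known entry to flavanones; the pyridine-oxazoline ligand differentiates the enone faces in the aryl transfer and sets C2, and the base-free medium spares the mesylates and avoids ring opening of the flavanone.

Step 12
Reactants: 19 flavanone
Product: 20 (2R,4R)-2-[4-(benzyloxy)phenyl]-4-hydroxy-3,4-dihydro-2H-chromene-7,8-diyl dimethanesulfonate
Conditions: NaBH4, THF/MeOH, −10 to 0 °C
Reagents that add atoms: none
Why: Hydride reduction of the ketone, expected to give the 2,4-cis alcohol; the carbinol centre is removed in the next step, so its configuration is immaterial.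

Step 13
Reactants: 20 flavan-4-ol
Product: 21 (2R)-2-[4-(benzyloxy)phenyl]-2H-chromene-7,8-diyl dimethanesulfonate
Conditions: Ph2S[OC(CF3)2Ph]2 (Martin sulfurane), CH2Cl2, 0 °C to rt
Reagents that add atoms: none
Why: Dehydration of the benzylic alcohol under neutral conditions at or below room temperature, chosen so that neither acid-induced ionisation of O1–C2 nor thermal electrocyclic ring opening of the chromene erodes C2.

Step 14
Reactants: 21 flav-3-ene
Product: 22 (2S,3R,4R)-2-[4-(benzyloxy)phenyl]-3,4-dihydroxy-3,4-dihydro-2H-chromene-7,8-diyl dimethanesulfonate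
Conditions: OsO4 (2 mol %), N-methylmorpholine N-oxide, acetone/H2O, 0 °C to rt
Reagents that add atoms: N-methylmorpholine N-oxide, C[N+]1([O-])CCOCC1; water, O
Why: Catalytic syn dihydroxylation on the face of the flav-3-ene away from the 2-aryl group, which sets C3 and C4 as the 2,3-trans-3,4-cis diol under control of C2.

Step 15
Reactants: 22 cis-diol
Product: 24 (2S,3R,4R)-3-(benzyloxy)-2-[4-(benzyloxy)phenyl]-4-hydroxy-3,4-dihydro-2H-chromene-7,8-diyl dimethanesulfonate, via stannylene acetal 23 (not isolated)
Conditions: Bu2SnO, toluene, reflux with removal of water; then BnBr, CsF, DMF, rt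
Reagents that add atoms: benzyl bromide, BrCc1ccccc1
Why: Stannylene-mediated monoalkylation of a cis-1,2-diol on a six-membered ring goes to the equatorial oxygen; O3 is equatorial while O4 is pseudoaxial, benzylic and peri-hindered, so the benzyl group should go to O3 and leave the 4-hydroxyl free.

Step 16
Reactants: 13 acid of unit A; 24 flavan-4-ol of unit B
Product: 25 ester of acid 13 with the 4-hydroxyl of 24 (all configurations unchanged)
Conditions: DCC, DMAP (0.3 equiv), CH2Cl2, 0 °C to rt
Reagents that add atoms: none
Why: Steglich esterification joins the halves through an acyl–oxygen bond with retention at C4 of unit B; the low temperature and substoichiometric DMAP limit β-elimination of the aryloxide from the activated acid.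

Step 17
Reactants: 25 ester
Product: 27 α-acetoxy ether in which the ester carbonyl carbon of 25 has become CH(OAc) (both acetal epimers), via aluminium hemiacetal 26 (not isolated)
Conditions: i-Bu2AlH (2 equiv), CH2Cl2, −78 °C; then pyridine, DMAP, Ac2O, −78 to −20 °C
Reagents that add atoms: acetic anhydride, CC(=O)OC(C)=O
Why: Reductive acetylation of an ester; the tetrahedral aluminium hemiacetal of an α-alkoxy ester is stable at −78 °C and is acylated in situ before it can collapse, and aryl mesylates and benzyl ethers are inert to i-Bu2AlH at this temperature; both acetal epimers lead to the same oxocarbenium ion.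

Step 18
Reactants: 27 α-acetoxy ether
Product: 29 (2R,3R,4R)-3,7,8-tris(benzyloxy)-2-[4-(benzyloxy)phenyl]chroman-4-yl (2S,3R,4R)-3-(benzyloxy)-2-[4-(benzyloxy)phenyl]-7,8-bis(mesyloxy)chroman-4-yl ether, via oxocarbenium triflate 28 (not isolated)
Conditions: Me3SiOTf (1.5 equiv), 2,6-di-tert-butyl-4-methylpyridine (2 equiv), CH2Cl2, −78 °C; Et3N then aqueous NaHCO3 at −78 °C
Reagents that add atoms: none
Why: Me3SiOTf silylates the acetate carbonyl of 27 and expels Me3SiOAc, leaving the (E)-oxocarbenium ion 28 whose oxygen substituent is unit B; the two mesylates on ring A of unit B make heterolysis of the O–C4 bond of unit B slow relative to ring closure. The arene carbon ortho to the ether oxygen and para to the 7-benzyloxy group (the only free ortho position; the 4-benzyloxyphenyl ring has no activated carbon within reach) attacks the cationic carbon and the hindered pyridine takes the proton, the closest known reaction type being the Lewis-acid cyclisation of 3-aryloxypropanal acetals and α-acetoxy ethers onto arenes (oxa-Pictet–Spengler-type formation of 4-alkoxychromans). Ring C of unit A closes in a six-membered mode that is exo with respect to the C=O+ bond (6-exo-trig). The new stereocentre C4 is controlled by C2 and C3 through a chair-like transition state in which the 4-benzyloxyphenyl group at C2 is equatorial, the C3 benzyloxy group is therefore axial, and the exocyclic oxocarbenium oxygen takes the equatorial site, as it does in carbonyl-ene and Prins closures with an exocyclic C=O+; this places O4 cis to O3. The step needs chemoselective ionisation (secured by acetate against alkoxide as leaving group), regioselective arylation (secured by the substitution pattern of ring A) and kinetic control, since 29 is a 2,4-dialkoxybenzyl ether whose re-ionisation would lead to the 3,4-trans ether; the base, the low temperature and the cold basic quench are there to prevent that.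

Step 19
Reactants: 29 bis-mesylate
Product: 30 (2R,3R,4R)-3,7,8-tris(benzyloxy)-2-[4-(benzyloxy)phenyl]chroman-4-yl (2S,3R,4R)-3-(benzyloxy)-2-[4-(benzyloxy)phenyl]-7,8-dihydroxychroman-4-yl ether
Conditions: i-Pr2NLi (LDA, 5 equiv), THF, −78 to 0 °C; AcOH
Reagents that add atoms: none
Why: LDA deprotonates the methyl group of each aryl mesylate and the anion fragments to sulfene and the phenoxide, a known low-temperature cleavage of aryl methanesulfonates; without heat or a nucleophile the phenoxide para to C4 of unit B should not expel the alkoxide.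

Step 20
Reactants: 30 hexabenzyl ether
Product: 31 target, (2R,3R,4R)-3,7,8-trihydroxy-2-(4-hydroxyphenyl)chroman-4-yl (2S,3R,4R)-3,7,8-trihydroxy-2-(4-hydroxyphenyl)chroman-4-yl ether
Conditions: H2 (1 atm), Pd(OH)2/C, THF/MeOH, rt, stopped at full conversion, argon work-up
Reagents that add atoms: none
Why: Neutral hydrogenolysis of four aryl benzyl ethers and two secondary alkyl benzyl ethers; the interflavan link is a hindered di-secondary dibenzylic ether and should be cleaved far more slowly, and no acid or base is present that could ionise C4–O or form a quinone methide.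

## Compound list

1 | (4S)-4-benzyl-3-[(benzyloxy)acetyl]-1,3-oxazolidin-2-one | O=C(COCc1ccccc1)N1[C@@H](Cc2ccccc2)COC1=O | starting material
2 | 4-(benzyloxy)benzaldehyde | O=Cc1ccc(OCc2ccccc2)cc1 | starting material
3 | (Z)-dibutylboron enolate of 1 | CCCCB(CCCC)O/C(N1[C@@H](Cc2ccccc2)COC1=O)=C\OCc1ccccc1 | intermediate
4 | (4S)-4-benzyl-3-[(2S,3R)-2-(benzyloxy)-3-[4-(benzyloxy)phenyl]-3-hydroxypropanoyl]-1,3-oxazolidin-2-one | c1ccccc1COc1ccc(cc1)[C@@H](O)[C@H](OCc1ccccc1)C(=O)N1[C@@H](Cc2ccccc2)COC1=O | intermediate
5 | (1R,2R)-2-(benzyloxy)-1-[4-(benzyloxy)phenyl]propane-1,3-diol | c1ccccc1COc1ccc(cc1)[C@@H](O)[C@H](OCc1ccccc1)CO | intermediate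
6 | (1R,2R)-2-(benzyloxy)-1-[4-(benzyloxy)phenyl]-3-[(triisopropylsilyl)oxy]propan-1-ol | c1ccccc1COc1ccc(cc1)[C@@H](O)[C@H](OCc1ccccc1)CO[Si](C(C)C)(C(C)C)C(C)C | intermediate
7 | 3-bromobenzene-1,2-diol (3-bromocatechol) | Oc1cccc(Br)c1O | starting material
8 | 1,2-bis(benzyloxy)-3-bromobenzene | Brc1cccc(OCc2ccccc2)c1OCc1ccccc1 | intermediate
9 | 1,2-bis(benzyloxy)-3-iodobenzene | Ic1cccc(OCc2ccccc2)c1OCc1ccccc1 | intermediate
10 | [(2R,3R)-2-(benzyloxy)-3-[4-(benzyloxy)phenyl]-3-[2,3-bis(benzyloxy)phenoxy]propoxy]triisopropylsilane | c1ccccc1COc1ccc(cc1)[C@@H](Oc1cccc(OCc2ccccc2)c1OCc1ccccc1)[C@H](OCc1ccccc1)CO[Si](C(C)C)(C(C)C)C(C)C | intermediate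
11 | (2R,3R)-2-(benzyloxy)-3-[4-(benzyloxy)phenyl]-3-[2,3-bis(benzyloxy)phenoxy]propan-1-ol | c1ccccc1COc1ccc(cc1)[C@@H](Oc1cccc(OCc2ccccc2)c1OCc1ccccc1)[C@H](OCc1ccccc1)CO | intermediate
12 | (2S,3R)-2-(benzyloxy)-3-[4-(benzyloxy)phenyl]-3-[2,3-bis(benzyloxy)phenoxy]propanal | c1ccccc1COc1ccc(cc1)[C@@H](Oc1cccc(OCc2ccccc2)c1OCc1ccccc1)[C@H](OCc1ccccc1)C=O | intermediate
13 | (2S,3R)-2-(benzyloxy)-3-[4-(benzyloxy)phenyl]-3-[2,3-bis(benzyloxy)phenoxy]propanoic acid | c1ccccc1COc1ccc(cc1)[C@@H](Oc1cccc(OCc2ccccc2)c1OCc1ccccc1)[C@H](OCc1ccccc1)C(=O)O | intermediate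
14 | 1-(2,3,4-trihydroxyphenyl)ethan-1-one (gallacetophenone) | CC(=O)c1ccc(O)c(O)c1O | starting material
15 | 4-acetyl-3-hydroxy-1,2-phenylene dimethanesulfonate | CC(=O)c1ccc(OS(C)(=O)=O)c(OS(C)(=O)=O)c1O | intermediate
16 | 4-[(2E)-3-(dimethylamino)prop-2-enoyl]-3-hydroxy-1,2-phenylene dimethanesulfonate | CN(C)/C=C/C(=O)c1ccc(OS(C)(=O)=O)c(OS(C)(=O)=O)c1O | intermediate
17 | 4-oxo-4H-chromene-7,8-diyl dimethanesulfonate | O=c1ccoc2c(OS(C)(=O)=O)c(OS(C)(=O)=O)ccc12 | intermediate
18 | [4-(benzyloxy)phenyl]boronic acid | OB(O)c1ccc(OCc2ccccc2)cc1 | starting material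
19 | (2R)-2-[4-(benzyloxy)phenyl]-4-oxo-3,4-dihydro-2H-chromene-7,8-diyl dimethanesulfonate | O=C1C[C@H](c2ccc(OCc3ccccc3)cc2)Oc2c1ccc(OS(C)(=O)=O)c2OS(C)(=O)=O | intermediate
20 | (2R,4R)-2-[4-(benzyloxy)phenyl]-4-hydroxy-3,4-dihydro-2H-chromene-7,8-diyl dimethanesulfonate | O[C@@H]1C[C@H](c2ccc(OCc3ccccc3)cc2)Oc2c1ccc(OS(C)(=O)=O)c2OS(C)(=O)=O | intermediate
21 | (2R)-2-[4-(benzyloxy)phenyl]-2H-chromene-7,8-diyl dimethanesulfonate | C1=C[C@H](c2ccc(OCc3ccccc3)cc2)Oc2c1ccc(OS(C)(=O)=O)c2OS(C)(=O)=O | intermediate
22 | (2S,3R,4R)-2-[4-(benzyloxy)phenyl]-3,4-dihydroxy-3,4-dihydro-2H-chromene-7,8-diyl dimethanesulfonate | O[C@@H]1c2ccc(OS(C)(=O)=O)c(OS(C)(=O)=O)c2O[C@@H](c2ccc(OCc3ccccc3)cc2)[C@@H]1O | intermediate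
23 | 2,2-dibutyl-1,3,2-dioxastannolane formed across O3 and O4 of 22 | CCCC[Sn]1(CCCC)O[C@@H]2c3ccc(OS(C)(=O)=O)c(OS(C)(=O)=O)c3O[C@@H](c3ccc(OCc4ccccc4)cc3)[C@@H]2O1 | intermediate
24 | (2S,3R,4R)-3-(benzyloxy)-2-[4-(benzyloxy)phenyl]-4-hydroxy-3,4-dihydro-2H-chromene-7,8-diyl dimethanesulfonate | O[C@@H]1c2ccc(OS(C)(=O)=O)c(OS(C)(=O)=O)c2O[C@@H](c2ccc(OCc3ccccc3)cc2)[C@@H]1OCc1ccccc1 | intermediate
25 | ester of acid 13 with the 4-hydroxyl of 24 | c1ccccc1COc1ccc(cc1)[C@@H](Oc1cccc(OCc2ccccc2)c1OCc1ccccc1)[C@H](OCc1ccccc1)C(=O)O[C@@H]1c2ccc(OS(C)(=O)=O)c(OS(C)(=O)=O)c2O[C@@H](c2ccc(OCc3ccccc3)cc2)[C@@H]1OCc1ccccc1 | intermediate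
26 | diisobutylaluminium hemiacetal of 25 | c1ccccc1COc1ccc(cc1)[C@@H](Oc1cccc(OCc2ccccc2)c1OCc1ccccc1)[C@H](OCc1ccccc1)C(O[Al](CC(C)C)CC(C)C)O[C@@H]1c2ccc(OS(C)(=O)=O)c(OS(C)(=O)=O)c2O[C@@H](c2ccc(OCc3ccccc3)cc2)[C@@H]1OCc1ccccc1 | intermediate
27 | α-acetoxy ether: the carbonyl carbon of 25 as CH(OAc), acetal centre as both epimers | c1ccccc1COc1ccc(cc1)[C@@H](Oc1cccc(OCc2ccccc2)c1OCc1ccccc1)[C@H](OCc1ccccc1)C(OC(C)=O)O[C@@H]1c2ccc(OS(C)(=O)=O)c(OS(C)(=O)=O)c2O[C@@H](c2ccc(OCc3ccccc3)cc2)[C@@H]1OCc1ccccc1 | intermediate
28 | oxocarbenium triflate from 27 by loss of acetate | c1ccccc1COc1ccc(cc1)[C@@H](Oc1cccc(OCc2ccccc2)c1OCc1ccccc1)[C@H](OCc1ccccc1)C=[O+][C@@H]1c2ccc(OS(C)(=O)=O)c(OS(C)(=O)=O)c2O[C@@H](c2ccc(OCc3ccccc3)cc2)[C@@H]1OCc1ccccc1.[O-]S(=O)(=O)C(F)(F)F | intermediate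
29 | protected dimer: unit A (2R,3R,4R) with 3,7,8,4'-tetra-O-benzyl; unit B (2S,3R,4R) with 3,4'-di-O-benzyl and 7,8-di-O-mesyl | c1ccccc1COc1ccc(cc1)[C@H]1Oc2c(ccc(OCc3ccccc3)c2OCc2ccccc2)[C@@H](O[C@@H]2c3ccc(OS(C)(=O)=O)c(OS(C)(=O)=O)c3O[C@@H](c3ccc(OCc4ccccc4)cc3)[C@@H]2OCc2ccccc2)[C@H]1OCc1ccccc1 | intermediate
30 | hexabenzyl ether: 29 with the 7- and 8-hydroxyls of unit B free | c1ccccc1COc1ccc(cc1)[C@H]1Oc2c(ccc(OCc3ccccc3)c2OCc2ccccc2)[C@@H](O[C@@H]2c3ccc(O)c(O)c3O[C@@H](c3ccc(OCc4ccccc4)cc3)[C@@H]2OCc2ccccc2)[C@H]1OCc1ccccc1 | intermediate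
31 | (2R,3R,4R)-3,7,8-trihydroxy-2-(4-hydroxyphenyl)chroman-4-yl (2S,3R,4R)-3,7,8-trihydroxy-2-(4-hydroxyphenyl)chroman-4-yl ether | Oc1ccc([C@H]2Oc3c(ccc(O)c3O)[C@@H](O[C@@H]3c4ccc(O)c(O)c4O[C@@H](c4ccc(O)cc4)[C@@H]3O)[C@H]2O)cc1 | target

## Step count and risks

Total: 20 steps. Longest linear sequence: 12 steps (14 to 31, steps 9–20). The unit A branch contributes 6 steps from 1 and 2 to acid 13, plus 2 steps for iodide 9.

**Step 18 (key step).**
- Most likely failure: poor facial selectivity at the oxocarbenium carbon. The chair with the oxocarbenium oxygen axial is dipole-minimised (C3–O anti to C=O+) and avoids the peri interaction, and it leads to the 3,4-trans ether.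
- Second failure mode: re-ionisation of the product at C4 of unit A under the Lewis acid, with loss of unit B.
- First variable to change: a bidentate Lewis acid that can bridge O3 and the acetal oxygen.
- Fallback (sets out from acid 13 and alcohol 24, returns at 29): ring C of unit A is closed first by intramolecular Friedel–Crafts acylation of 13 ((CF3CO)2O, CH2Cl2, 0 °C) to the 2,3-cis flavan-4-one F1. Alcohol 24 is converted into its trimethylsilyl ether F2 (Me3SiCl, imidazole). Reductive etherification of F1 with F2 (Et3SiH, catalytic Me3SiOTf, CH2Cl2, −78 °C) passes through the ring-bound benzylic oxocarbenium ion; hydride should add trans to the axial 3-benzyloxy group, which leaves the unit B oxygen cis to O3.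

**Step 6.**
- Most likely failure: slow C–O coupling of a hindered secondary alkoxide with an ortho-alkoxy aryl iodide, with competing reduction of the iodide or base-induced silyl transfer.
- Fallback (sets out from 6, returns at 10): Dess–Martin oxidation gives the aryl ketone F3. Chelation-controlled reduction (Zn(BH4)2, Et2O, −20 °C) gives the anti alcohol F4. 2,3-Bis(benzyloxy)phenol F5 is made from bromide 8 (n-BuLi, B(OMe)3, then H2O2). Mitsunobu etherification of F4 with F5 (PPh3, DIAD, toluene, 0 °C) goes with inversion to 10.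

**Step 11.**
- Most likely failure: insufficient enantioselectivity or turnover with this electron-poor, 8-substituted chromone.
- Fallback (sets out from 17, returns at 20): racemic conjugate addition of 18 with Pd(OCOCF3)2 and 2,2'-bipyridine gives the racemic flavanone F6. Kinetic resolution by asymmetric transfer hydrogenation (RuCl(p-cymene)[(R,R)-TsDPEN], HCO2H/Et3N) reduces the 2R enantiomer to 20; the slower-reacting ketone enantiomer is separated.

**Step 16.**
- Most likely failure: incomplete acylation of the pseudoaxial, peri-hindered benzylic hydroxyl by a doubly branched acid, or β-elimination of the aryloxide from the activated acid.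
- Fallback (sets out from 24, returns at 25): Dess–Martin oxidation gives the trans 3-benzyloxyflavan-4-one F7. NaBH4 gives the 3,4-trans alcohol F8 (equatorial hydroxyl). Mitsunobu esterification of F8 with acid 13 (PPh3, DIAD) inverts C4 to give 25.

## Further compounds

F1 | step 18 | (2R,3S)-3,7,8-tris(benzyloxy)-2-[4-(benzyloxy)phenyl]-2,3-dihydro-4H-chromen-4-one | c1ccccc1COc1ccc(cc1)[C@H]1Oc2c(ccc(OCc3ccccc3)c2OCc2ccccc2)C(=O)[C@H]1OCc1ccccc1
F2 | step 18 | trimethylsilyl ether of 24 at O4 | C[Si](C)(C)O[C@@H]1c2ccc(OS(C)(=O)=O)c(OS(C)(=O)=O)c2O[C@@H](c2ccc(OCc3ccccc3)cc2)[C@@H]1OCc1ccccc1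
F3 | step 6 | (2R)-2-(benzyloxy)-1-[4-(benzyloxy)phenyl]-3-[(triisopropylsilyl)oxy]propan-1-one | c1ccccc1COc1ccc(cc1)C(=O)[C@H](OCc1ccccc1)CO[Si](C(C)C)(C(C)C)C(C)C
F4 | step 6 | (1S,2R)-2-(benzyloxy)-1-[4-(benzyloxy)phenyl]-3-[(triisopropylsilyl)oxy]propan-1-ol | c1ccccc1COc1ccc(cc1)[C@H](O)[C@H](OCc1ccccc1)CO[Si](C(C)C)(C(C)C)C(C)C
F5 | step 6 | 2,3-bis(benzyloxy)phenol | Oc1cccc(OCc2ccccc2)c1OCc1ccccc1
F6 | step 11 | racemic 2-[4-(benzyloxy)phenyl]-4-oxo-3,4-dihydro-2H-chromene-7,8-diyl dimethanesulfonate | O=C1CC(c2ccc(OCc3ccccc3)cc2)Oc2c1ccc(OS(C)(=O)=O)c2OS(C)(=O)=O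
F7 | step 16 | (2S,3S)-3-(benzyloxy)-2-[4-(benzyloxy)phenyl]-4-oxo-3,4-dihydro-2H-chromene-7,8-diyl dimethanesulfonate | O=C1c2ccc(OS(C)(=O)=O)c(OS(C)(=O)=O)c2O[C@@H](c2ccc(OCc3ccccc3)cc2)[C@@H]1OCc1ccccc1
F8 | step 16 | (2S,3R,4S)-3-(benzyloxy)-2-[4-(benzyloxy)phenyl]-4-hydroxy-3,4-dihydro-2H-chromene-7,8-diyl dimethanesulfonate | O[C@H]1c2ccc(OS(C)(=O)=O)c(OS(C)(=O)=O)c2O[C@@H](c2ccc(OCc3ccccc3)cc2)[C@@H]1OCc1ccccc1
A1 | alternative 1 | all-cis 4-O-4 dimer, both units (2R,3R,4R), 3,7,8-tri-O-benzyl on each unit, 4'-O-triisopropylsilyl on unit A, free 4'-hydroxyl on unit B | CC(C)[Si](C(C)C)(C(C)C)Oc1ccc([C@H]2Oc3c(ccc(OCc9ccccc9)c3OCc9ccccc9)[C@@H](O[C@@H]3c4ccc(OCc9ccccc9)c(OCc9ccccc9)c4O[C@H](c4ccc(O)cc4)[C@@H]3OCc9ccccc9)[C@H]2OCc9ccccc9)cc1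
A2 | alternative 1 | C2 epimer of A1 in unit B (unit B 2S,3R,4R) | CC(C)[Si](C(C)C)(C(C)C)Oc1ccc([C@H]2Oc3c(ccc(OCc9ccccc9)c3OCc9ccccc9)[C@@H](O[C@@H]3c4ccc(OCc9ccccc9)c(OCc9ccccc9)c4O[C@@H](c4ccc(O)cc4)[C@@H]3OCc9ccccc9)[C@H]2OCc9ccccc9)cc1
A3 | alternative 2 | open-chain octabenzyl dibromo diol: both O1–C8a bonds of A4 replaced by C2–OH and C8a–Br | c1ccccc1COc1ccc(cc1)[C@@H](O)[C@H](OCc1ccccc1)[C@H](O[C@H](c1ccc(OCc2ccccc2)c(OCc2ccccc2)c1Br)[C@@H](OCc1ccccc1)[C@@H](O)c1ccc(OCc2ccccc2)cc1)c1ccc(OCc2ccccc2)c(OCc2ccccc2)c1Br
A4 | alternative 2 | octa-O-benzyl ether of the target | c9ccccc9COc1ccc([C@H]2Oc3c(ccc(OCc9ccccc9)c3OCc9ccccc9)[C@@H](O[C@@H]3c4ccc(OCc9ccccc9)c(OCc9ccccc9)c4O[C@@H](c4ccc(OCc9ccccc9)cc4)[C@@H]3OCc9ccccc9)[C@H]2OCc9ccccc9)cc1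
A5 | alternative 3 | 2,3-bis(benzyloxy)-4-chlorocyclobut-2-en-1-one | O=C1C(Cl)C(OCc2ccccc2)=C1OCc1ccccc1
A6 | alternative 3 | (E)-tributylstannyl alkene carrying the open unit B chain (C4 ether to closed unit A, 3-O-benzyl, 2-O-triethylsilyl) | CCCC[Sn](CCCC)(CCCC)/C=C/[C@@H](O[C@@H]1c2ccc(OCc9ccccc9)c(OCc9ccccc9)c2O[C@H](c2ccc(OCc9ccccc9)cc2)[C@@H]1OCc9ccccc9)[C@@H](OCc9ccccc9)[C@H](O[Si](CC)(CC)CC)c1ccc(OCc9ccccc9)cc1
A7 | alternative 3 | 2,3-bis(benzyloxy)phenol bearing the open unit B chain ortho to the new hydroxyl | Oc1c(OCc9ccccc9)c(OCc9ccccc9)ccc1[C@@H](O[C@@H]1c2ccc(OCc9ccccc9)c(OCc9ccccc9)c2O[C@H](c2ccc(OCc9ccccc9)cc2)[C@@H]1OCc9ccccc9)[C@@H](OCc9ccccc9)[C@H](O[Si](CC)(CC)CC)c1ccc(OCc9ccccc9)cc1
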